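The target is C2-symmetric about the bridging methine, and in each benzene ring the pyran oxygen O1 sits ortho to the acyl carbon C8 while C5–OH and C7–OH flank the bridge at C6. The route therefore builds the open, bridged bis(acylphloroglucinol) first and closes both pyran rings last and together: a two-directional double formal [3+3] annulation with 3-methylbut-2-enal (condensation, then 6π-oxa-electrocyclisation) forms C4–C4a and O1–C2 in both halves in one operation. In the precursor the phenol para to each acyl group is benzylated, so each ring offers one free carbon and one free neighbouring phenol, which fixes the ring-fusion regiochemistry. Hydrogenation with debenzylation then gives the target.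

Key step: step 4

Assumption: CIP analysis of the given SMILES gives (R) at both acyl α-carbons, the bridging carbon carries two identical aryl groups and is not a stereocentre, and (R)-2-methylbutanoic acid and 6-methylheptanal are taken as purchasable.

Step 1
Reactants: 1 phloroglucinol (benzene-1,3,5-triol); 2 (R)-2-methylbutanoic acid
Product: 4 (2R)-2-methyl-1-(2,4,6-trihydroxyphenyl)butan-1-one, via (R)-2-methylbutanoyl chloride 3 (not isolated)
Conditions: 2, (COCl)2 (1.0 equiv), DMF (cat.), CH2Cl2, 0 °C → rt; then 1, AlCl3 (4 equiv), PhNO2/CH2Cl2, 0 °C → rt; aq. HCl work-up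
Reagents that add atoms: none
Why: Acid chloride formation followed by Friedel–Crafts C-acylation of the threefold-symmetric triol (all three ring positions equivalent, second acylation disfavoured by the first acyl group) should carry the stereocentre of 2 through unchanged, because neither acylium formation nor arene attack breaks a bond at the α-carbon and the low temperature disfavours enolisation of the aluminium-chelated ketone.

Step 2
Reactants: 4 (2R)-2-methyl-1-(2,4,6-trihydroxyphenyl)butan-1-one
Product: 5 (2R)-1-[4-(benzyloxy)-2,6-dihydroxyphenyl]-2-methylbutan-1-one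
Conditions: BnBr (1.0 equiv), K2CO3 (1.1 equiv), DMF, 0 °C → rt
Reagents that add atoms: benzyl bromide, BrCc1ccccc1
Why: Williamson etherification should select the 4-OH, which is para to the acyl group, the most acidic phenol (a vinylogous carboxylic acid) and not engaged in the hydrogen bond to the carbonyl, so that the two free ring positions of 5 remain equivalent.

Step 3
Reactants: 5 (2R)-1-[4-(benzyloxy)-2,6-dihydroxyphenyl]-2-methylbutan-1-one (two molecules are incorporated); 6 6-methylheptanal
Product: 8 1,1-bis[6-(benzyloxy)-2,4-dihydroxy-3-((2R)-2-methylbutanoyl)phenyl]-6-methylheptane, via benzylic carbinol 7 (not isolated)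
Conditions: 5 (3 equiv, excess recovered), 6 (1 equiv, slow addition), NaOAc (20 mol %), AcOH, 70 °C
Reagents that add atoms: none
Why: Knoevenagel-type hydroxyalkylation at one of the two equivalent ring carbons gives carbinol 7, which should lose water through the adjacent free phenol to an o-quinone methide that a second molecule of 5 traps by Michael-type (Friedel–Crafts) addition, the excess of 5 suppressing chain extension and the new methine carrying two identical aryl groups and therefore being no stereocentre.

Step 4
Reactants: 8 1,1-bis[6-(benzyloxy)-2,4-dihydroxy-3-((2R)-2-methylbutanoyl)phenyl]-6-methylheptane; 9 3-methylbut-2-enal (two molecules are incorporated)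
Product: 12 1,1-bis[5-(benzyloxy)-7-hydroxy-2,2-dimethyl-8-((2R)-2-methylbutanoyl)-2H-chromen-6-yl]-6-methylheptane, via mono-o-quinone methide 10 (not isolated), via mono-chromene 11 (not isolated)
Conditions: 9 (5 equiv), ethylenediammonium diacetate (EDDA, 40 mol %), toluene, 110 °C, 4 Å MS
Reagents that add atoms: none
Why: EDDA converts 9 into an iminium ion that is attacked by the only unsubstituted carbon of each ring, and loss of the amine gives the o-quinone methide (1-oxatriene) 10, which closes by thermal 6π-oxa-electrocyclisation to the 2H-pyran, after which the second ring of mono-chromene 11 follows the same path. The closest known reaction type is the formal [3+3] chromene annulation of enals with phloroglucinols (Knoevenagel condensation/oxa-electrocyclisation), which is established for acylphloroglucinols that retain a single free position next to an ether oxygen. Each of the two pyran rings is closed at the O1–C2 bond by a disrotatory 6π-electrocyclisation of a cis-dienone after intermolecular formation of C4–C4a, so no Baldwin constraint applies. No stereocentre is created (C2 carries two methyl groups and the bridging carbon is stereogenic only in 11, not in 12), and the buffered, near-neutral medium should leave the two α-acyl centres untouched. The step needs regioselectivity in the choice of the ring oxygen, and the benzyl ethers secure it: next to the reacting carbon only the phenol ortho to the acyl group is free, so O1 must end up ortho to C8, while the β,β-disubstitution of 9 directs attack to the carbonyl carbon and not to the β-carbon. As both halves are identical, the two annulations should converge on a single bis-adduct, driven by re-aromatisation.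

Step 5
Reactants: 12 1,1-bis[5-(benzyloxy)-7-hydroxy-2,2-dimethyl-8-((2R)-2-methylbutanoyl)-2H-chromen-6-yl]-6-methylheptane
Product: 13 1,1-bis[5,7-dihydroxy-2,2-dimethyl-8-((2R)-2-methylbutanoyl)-3,4-dihydro-2H-chromen-6-yl]-6-methylheptane (CNP0324275.1)
Conditions: H2 (1 atm), 10% Pd/C, EtOAc/MeOH, rt
Reagents that add atoms: none
Why: Heterogeneous hydrogenation should saturate the two cis-disubstituted chromene C3=C4 bonds and cleave the two aryl benzyl ethers by hydrogenolysis in the same operation under neutral conditions, which leave the hydrogen-bonded, doubly ortho-substituted aryl ketones, the diarylmethine and the α-acyl stereocentres unchanged.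

Compound list
1 | phloroglucinol (benzene-1,3,5-triol) | Oc1cc(O)cc(O)c1 | starting material
2 | (R)-2-methylbutanoic acid | CC[C@@H](C)C(=O)O | starting material
3 | (R)-2-methylbutanoyl chloride | CC[C@@H](C)C(=O)Cl | intermediate
4 | (2R)-2-methyl-1-(2,4,6-trihydroxyphenyl)butan-1-one | CC[C@@H](C)C(=O)c1c(O)cc(O)cc1O | intermediate
5 | (2R)-1-[4-(benzyloxy)-2,6-dihydroxyphenyl]-2-methylbutan-1-one | CC[C@@H](C)C(=O)c1c(O)cc(OCc2ccccc2)cc1O | intermediate
6 | 6-methylheptanal | CC(C)CCCCC=O | starting material
7 | (2R)-1-[4-(benzyloxy)-2,6-dihydroxy-3-(1-hydroxy-6-methylheptyl)phenyl]-2-methylbutan-1-one (benzylic carbinol, carbinol configuration unassigned) | CC[C@@H](C)C(=O)c1c(O)cc(OCc2ccccc2)c(C(O)CCCCC(C)C)c1O | intermediate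
8 | 1,1-bis[6-(benzyloxy)-2,4-dihydroxy-3-((2R)-2-methylbutanoyl)phenyl]-6-methylheptane | CC[C@@H](C)C(=O)c1c(O)cc(OCc2ccccc2)c(C(CCCCC(C)C)c2c(OCc3ccccc3)cc(O)c(C(=O)[C@H](C)CC)c2O)c1O | intermediate
9 | 3-methylbut-2-enal | CC(C)=CC=O | starting material
10 | mono-o-quinone methide of 8 (one ring as 6-(3-methylbut-2-enylidene)cyclohexa-2,4-dienone, exocyclic alkene geometry unassigned; other ring as in 8) | CC[C@@H](C)C(=O)C1=C(O)C(C(CCCCC(C)C)c2c(OCc3ccccc3)cc(O)c(C(=O)[C@H](C)CC)c2O)=C(OCc2ccccc2)C(=CC=C(C)C)C1=O | intermediate
11 | mono-chromene (one ring annulated as in 12, the other as in 8; bridging carbon configuration unassigned) | CC[C@@H](C)C(=O)c1c(O)c(C(CCCCC(C)C)c2c(OCc3ccccc3)cc(O)c(C(=O)[C@H](C)CC)c2O)c(OCc2ccccc2)c2c1OC(C)(C)C=C2 | intermediate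
12 | 1,1-bis[5-(benzyloxy)-7-hydroxy-2,2-dimethyl-8-((2R)-2-methylbutanoyl)-2H-chromen-6-yl]-6-methylheptane | CC[C@@H](C)C(=O)c1c(O)c(C(CCCCC(C)C)c2c(O)c(C(=O)[C@H](C)CC)c3OC(C)(C)C=Cc3c2OCc4ccccc4)c(OCc2ccccc2)c2c1OC(C)(C)C=C2 | intermediate
13 | 1,1-bis[5,7-dihydroxy-2,2-dimethyl-8-((2R)-2-methylbutanoyl)-3,4-dihydro-2H-chromen-6-yl]-6-methylheptane (CNP0324275.1) | CC[C@@H](C)C(=O)c1c(O)c(C(CCCCC(C)C)c2c(O)c3c(c(C(=O)[C@H](C)CC)c2O)OC(C)(C)CC3)c(O)c2c1OC(C)(C)CC2 | target

Total step count: 5
Longest linear sequence: 5 steps (1/2 → 4 → 5 → 8 → 12 → 13)

Steps most likely to fail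

Step 4 (key step). The reaction may stall after the first annulation because the second ring is congested. The diarylmethine bridge may also undergo thermal retro-Michael scission, or the amine may cause epimerisation α to the ketones. The fallback sets out from 8 and returns at 13, and it closes the rings by a cationic instead of a pericyclic path. Compound 8 is treated with 2-methylbut-3-en-2-ol and BF3·OEt2 in dioxane at rt. Friedel–Crafts prenylation at the single free carbon of each ring, followed by Markovnikov hydroalkoxylation by the only adjacent free phenol, should give the bis-chroman dibenzyl ether 1,1-bis[5-(benzyloxy)-7-hydroxy-2,2-dimethyl-8-((2R)-2-methylbutanoyl)chroman-6-yl]-6-methylheptane F1. Hydrogenolysis of F1 (H2, Pd/C, EtOAc) then gives 13.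

Step 3. Chain extension may compete because 5 has two equivalent nucleophilic positions. Capture of the o-quinone methide at the carbon flanked by OH and OBn may also be slow, which allows tautomerisation to an alkenylphenol. The fallback sets out from 5 and returns at 12, and it inverts the order of events so that each arene has only one free position when the bridge is made. Compound 5 is annulated with one equivalent of 9 (EDDA, toluene, 110 °C) to give (2R)-1-[5-(benzyloxy)-7-hydroxy-2,2-dimethyl-2H-chromen-8-yl]-2-methylbutan-1-one F2. Two equivalents of F2 are then condensed with 6 (NaOAc, AcOH, 70 °C) to give 12.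

Step 1. Enantiomeric purity may erode through enolisation of the Lewis-acid-bound ketone or through ketene formation from the acylium ion. The fallback sets out from 1 and 2 and returns at 4, and it acylates with an aryllithium instead of an acylium ion. Compound 1 is converted into 1,3,5-tris(methoxymethoxy)benzene F3 (MOMCl, i-Pr2NEt, CH2Cl2). Compound 2 is converted into the Weinreb amide (2R)-N-methoxy-N,2-dimethylbutanamide F4 (CDI, then MeNHOMe·HCl, CH2Cl2). Ortho-lithiation of F3 (n-BuLi, THF, 0 °C) and addition to F4 at −78 °C should give (2R)-2-methyl-1-[2,4,6-tris(methoxymethoxy)phenyl]butan-1-one F5 through a chelated tetrahedral intermediate that cannot enolise. Mild acetal cleavage (HCl, MeOH, rt) then returns 4.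

Further compounds
F1 | step 4 | 1,1-bis[5-(benzyloxy)-7-hydroxy-2,2-dimethyl-8-((2R)-2-methylbutanoyl)chroman-6-yl]-6-methylheptane | CC[C@@H](C)C(=O)c1c(O)c(C(CCCCC(C)C)c2c(O)c(C(=O)[C@H](C)CC)c3OC(C)(C)CCc3c2OCc4ccccc4)c(OCc2ccccc2)c2c1OC(C)(C)CC2
F2 | step 3 | (2R)-1-[5-(benzyloxy)-7-hydroxy-2,2-dimethyl-2H-chromen-8-yl]-2-methylbutan-1-one | CC[C@@H](C)C(=O)c1c(O)cc(OCc2ccccc2)c2c1OC(C)(C)C=C2
F3 | step 1 | 1,3,5-tris(methoxymethoxy)benzene | COCOc1cc(OCOC)cc(OCOC)c1
F4 | step 1 | (2R)-N-methoxy-N,2-dimethylbutanamide | CC[C@@H](C)C(=O)N(C)OC
F5 | step 1 | (2R)-2-methyl-1-[2,4,6-tris(methoxymethoxy)phenyl]butan-1-one | CC[C@@H](C)C(=O)c1c(OCOC)cc(OCOC)cc1OCOC
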